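## Structural features

Coloratanin A (23) is an isoflavone: benzene ring A is fused to pyranone ring C, and ring B is bonded through C1′ to C3 of ring C. Ring A carries hydroxyls at C5 and C7 with a prenyl group at C6 between them, and C8 is unsubstituted. Ring B carries a hydroxyl at C4′ and, ortho to it at C3′, a 3-hydroxy-3-methylbutyl chain (a hydrated prenyl group). The target has no stereocentre, so none stand next to each other; the only one in the route is the transient C3 carbinol of 20, which is removed again. The fragile groups are the trisubstituted alkene flanked by two phenols (acid closes it to a dimethylchroman; radicals, electrophiles and hydrogenation attack it) and the tertiary alcohol (it ionises in acid, then eliminates or closes onto O4′). The real difficulty is regiochemical: the prenyl group must sit at C6 and not at C8, two positions that substitution of a 5,7-dioxygenated ring A distinguishes poorly. The 3-arylchromone must also be assembled under conditions that spare the alkene and the carbinol. The key step exploits the fact that, with ring C opened at C3–C4, both carbons are carbonyl carbons: C4 is an aldehyde on C4a of ring A and C3 an aryl ketone on C1′ of ring B, held together by the bridge C8a–O1–C2.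

## Logic of the disconnections

**23 ⇒ 22.** The four O–CH2OCH3 bonds at O5, O7, O4′ and the side-chain tertiary oxygen are restored. The phenols must be masked for the lithiation and the carbene step. The tertiary carbinol must be masked because step 12 uses a dehydrating reagent that cannot tell two tertiary alcohols apart. One kind of group on all four oxygens reduces the finish to one operation. The forward step needs acid mild enough that the C6 prenyl group does not close onto O5 or O7 and the side-chain carbinol does not ionise.

**22 ⇒ 20.** Water is added back across C2=C3, placing a hydroxyl on C3. This brings ring C to the oxidation level that an acyl-anion addition to a ketone delivers. The forward dehydration is regiochemically unambiguous, since only C2 carries β-hydrogens. It must occur at a tertiary carbinol next to a carbonyl, where ionisation is disfavoured, so a concerted syn-elimination reagent is required.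

**20 ⇒ 18.** The C3–C4 bond is cut, which opens ring C. The gain is large: the isoflavone skeleton reduces to an aryl ether between a salicylaldehyde and a phenacyl unit. The forward step must invert the polarity of the aldehyde carbon only and use the ketone as the acceptor. It must also avoid base-induced aldol closure of the C2 methylene onto the aldehyde. The connectivity of 18 and 20 was checked atom by atom against 23 and needs no change. Compound 18 is named from the aldehyde carbon with lowest locants.

**18 ⇒ 9 + 17.** The O1–C2 ether bond is cut. This is the most convergent point, dividing the molecule into a ring A half and a ring B half of similar size. The forward step is a phenoxide alkylation and must run under a weak base, for the same aldol reason. The electrophile is chosen as an α-chloroketone, activated in the flask by iodide.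

**9 ⇒ 8.** The C4–C4a bond (formyl to ring A) is cut. Compound 8 is mirror-symmetric, so its two positions ortho to the free hydroxyl are equivalent. Formylation can therefore give one aldehyde only, with the prenyl group para to the future O1, that is, at C6 and never at C8. The forward step needs a phenol-directed ortho-formylation that tolerates acetals and an alkene.

**8 ⇒ 7 ⇒ 3 + 4.** The aryl–CH2 bond of the prenyl group and then the O–Si bond are cut. The ring carbon between the two acetal oxygens is the one most readily lithiated. The third oxygen must carry a group that does not direct lithiation, survives butyllithium and comes off without touching the acetals. A silyl ether meets all three demands. A tris-acetal could not be unmasked selectively at the oxygen para to the prenyl group, so this differentiation is where the design is tightened.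

**3 ⇒ 2 ⇒ 1.** The O–Si bond and two O–acetal bonds are cut, reaching the threefold-symmetric triol. The forward bis-protection is statistical by nature and is accepted because it stands first, on the cheapest material.

**17 ⇒ 14 + 15.** The aryl–carbonyl bond C1′–C3 is cut. The two-carbon unit C3–C2 then arrives together with its leaving group. This avoids an electrophilic α-halogenation of an electron-rich aryl ketone that bears acid-labile acetals. The forward step needs an aryllithium that acylates faster than it deprotonates 15.

**14 ⇒ 13 ⇒ 12.** Two O–acetal bonds and the C–Br bond para to the phenolic oxygen are cut. The bromine marks the carbon that becomes C1′. The forward bromination must be para-selective on a 2-alkylphenol.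

**12 ⇒ 10.** The two C–CH3 bonds at the carbinol carbon are cut. The lactone 10 already holds the aryl–CH2–CH2–C(=O) chain ortho to the phenolic oxygen. A double addition of a methyl Grignard reagent therefore gives the whole side chain in one step.

## Other disconnections considered

**Alternative 1:** The cut removes C3–C1′ and O1–C2 in one operation.
- **Forward step:** The ortho-hydroxyaryl enaminone A2 and the ring B arenediazonium salt A3 would be combined under single-electron initiation (a photoredox catalyst and visible light). The aryl radical from A3 adds to the α-carbon of A2 and the α-amino radical is oxidised to an iminium ion. The C8a phenol closes onto it and dimethylamine leaves, giving A1. Fluoride and dilute acid would then unmask 23.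
- **In its favour:** Ring C arrives at the chromone oxidation level, so no dehydration is needed and the tertiary alcohol can stay free. On both points this is better than the chosen plan. A2 would derive from the same symmetric phenol 8, so control of the prenyl position is equal, and convergence is equal.
- **Against it here:** The aryl radical has no strong preference for the enaminone over the electron-rich prenyl alkene (addition or allylic hydrogen abstraction). The diazonium ion is itself an electrophile that can azo-couple at C8 of the free-phenol ring A and at the enaminone carbon. A3 must be made by amination or nitration, reduction and diazotisation of a ring B that carries an acid-sensitive tertiary alcohol and a silyl ether.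
- **Comparison:** Structurally the two plans are equally convergent. Mechanistically the chosen plan uses closed-shell steps in which alkene and arenes are spectators, whereas here a radical and a cationic electrophile are generated in their presence. In step count Alternative 1 would be about two steps shorter if A3 were accessible; this is a real advantage, offset by lower confidence in chemoselectivity.

**Alternative 2:** The cut takes ring A apart at four bonds (C8–C8a, C7–C8, C5–C6, C4a–C5), leaving a pyranone that already bears ring B.
- **Forward step:** Irradiation of the diazoketone A5 with the siloxyalkyne A6 would trigger Wolff rearrangement to a vinylketene and [2+2] addition of the alkyne. On warming, 4π opening and 6π closure would give the phenol A4. Fluoride and acid would finish.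
- **In its favour:** Each ring A substituent is placed by the mechanism: the hydroxyl at C5 from the ketene carbonyl, the prenyl group at C6 from the alkyl-bearing alkyne carbon, the silyloxy group at C7. Regiocontrol is thus the equal of the chosen plan and needs no symmetry argument. Four bonds form in one step, which is better in bond-forming efficiency. The chromone level is present throughout, and O5 emerges free and distinct from O7.
- **Against it here:** A5 requires a 5-aryl-4-oxopyran-2-carboxylic acid and a diazo-transfer or diazomethane step. The 4-pyranone is itself photoactive, and its C4a=C8a double bond, part of a vinylogous ester, must take part in the 6π closure. A6 is a hydrolytically sensitive ynol ether with its own multistep preparation. Ketenes are formed next to a nucleophilic alkene.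
- **Comparison:** Structurally this plan is bolder, since ring A is made and not bought. Mechanistically it is a cascade of reactive intermediates against one catalytic polar addition. In step count and handling safety it is worse, because both partners are multistep and a diazo compound is needed.

**Alternative 3:** The cut removes O1–C8a and C4–C4a, detaching ring A as an aryne.
- **Forward step:** Fluoride would release the C4a–C8a aryne from the ortho-silylaryl triflate A8, which is reachable from 8. The enolate oxygen of the formylacetate A9 would add at C8a, and the aryl anion at C4a would acylate on the ester. This gives A7, which is the same compound as 22, and one acid step would then give 23.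
- **In its favour:** The C5 acetal oxygen directs the nucleophile to the remote aryne carbon C8a and stabilises the anion at C4a, which is exactly the connectivity required. The chromone level is reached without a dehydration, one step better than the chosen plan after the union. Fluoride in an aprotic solvent is gentle to acetals and alkene. Convergence is equal.
- **Against it here:** The enolate of A9 is ambident, and β-dicarbonyl enolates ordinarily attack arynes through carbon, leading to acyl–alkylation and not O-arylation. The aryl anion can be quenched by the acidic formylacetate before it cyclises. The aryne can undergo an ene reaction with a prenyl alkene of a second molecule. A8 costs about three further steps from 8 (halogenation, silyl transfer, triflation).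
- **Comparison:** The building blocks and endgame are the same (A7 = 22), so the plans are structurally equal. Mechanistically, the chosen plan's selectivity follows from which carbonyl can form a Breslow intermediate; here it depends on O- versus C-attack of an ambident nucleophile on a very reactive intermediate. The total step count is about equal, since the step saved after the union is spent on A8 and A9.

Key step: step 11

Assumption: an achiral carbene is used, so 20 forms as a racemate; this is immaterial because C3 becomes sp2 in step 12 (the SMILES of 20 and 21 show one enantiomer).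

## Route

**Step 1**
Reactants: 1 phloroglucinol (benzene-1,3,5-triol)
Product: 2 3,5-bis(methoxymethoxy)phenol
Conditions: MOMCl (2.0 equiv), i-Pr2NEt (2.2 equiv), DMF, 0 °C → rt
Reagents that add atoms: chloromethyl methyl ether (MOMCl), COCCl
Why: O-alkylation of a threefold-symmetric triol to the methoxymethyl acetals; two equivalents should give the bis-ether as the main component of a statistical mixture, from which the mono- and tris-ethers are separable and the mono-ether can be resubmitted.

**Step 2**
Reactants: 2 3,5-bis(methoxymethoxy)phenol
Product: 3 [3,5-bis(methoxymethoxy)phenoxy]tri(propan-2-yl)silane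
Conditions: TIPSCl, imidazole, DMF, rt
Reagents that add atoms: chlorotri(propan-2-yl)silane (TIPSCl), CC(C)[Si](Cl)(C(C)C)C(C)C
Why: Standard silylation of a phenol; the bulky silyl ether is a poor directing group and shields its own ortho positions, so the next lithiation should occur only between the two acetal oxygens.

**Step 3**
Reactants: 3 [3,5-bis(methoxymethoxy)phenoxy]tri(propan-2-yl)silane; 4 prenyl bromide (1-bromo-3-methylbut-2-ene)
Product: 7 [3,5-bis(methoxymethoxy)-4-(3-methylbut-2-en-1-yl)phenoxy]tri(propan-2-yl)silane, via aryllithium 5 (not isolated), via arylcopper 6 (not isolated)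
Conditions: n-BuLi, THF, 0 °C; CuI (1.1 equiv), −40 °C; 4, −40 °C → rt
Reagents that add atoms: none
Why: Directed ortho-metalation at the carbon flanked by two methoxymethoxy groups (cooperative chelation), transmetalation to the arylcopper and SN2 allylation at the primary carbon of 4; the copper species should suppress SN2′ attack and metal–halogen exchange.

**Step 4**
Reactants: 7 [3,5-bis(methoxymethoxy)-4-(3-methylbut-2-en-1-yl)phenoxy]tri(propan-2-yl)silane
Product: 8 3,5-bis(methoxymethoxy)-4-(3-methylbut-2-en-1-yl)phenol
Conditions: TBAF, THF, 0 °C; aq. NH4Cl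
Reagents that add atoms: none
Why: Fluoride cleavage of an aryl silyl ether, driven by the Si–F bond; acetals and the alkene are inert.

**Step 5**
Reactants: 8 3,5-bis(methoxymethoxy)-4-(3-methylbut-2-en-1-yl)phenol
Product: 9 6-hydroxy-2,4-bis(methoxymethoxy)-3-(3-methylbut-2-en-1-yl)benzaldehyde
Conditions: MgCl2, Et3N, (CH2O)n, MeCN, reflux
Reagents that add atoms: paraformaldehyde (as formaldehyde), C=O
Why: Magnesium-mediated ortho-formylation of a phenol (Casiraghi–Skattebøl): the magnesium phenoxide delivers formaldehyde to the ortho carbon and a second formaldehyde oxidises the benzylic alkoxide by hydride transfer. The two ortho positions of 8 are equivalent by symmetry, so only one aldehyde can form, and the basic medium spares acetals and alkene.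

**Step 6**
Reactants: 10 3,4-dihydrocoumarin (chroman-2-one)
Product: 12 2-(3-hydroxy-3-methylbutyl)phenol, via ketone phenoxide 11 (not isolated)
Conditions: MeMgBr (3 equiv), THF, 0 °C → rt; aq. NH4Cl
Reagents that add atoms: methylmagnesium bromide, C[Mg]Br
Why: Double Grignard addition to a lactone: the first equivalent opens the ring to the methyl ketone (held as magnesium phenoxide 11) and the second gives the tertiary alkoxide.

**Step 7**
Reactants: 12 2-(3-hydroxy-3-methylbutyl)phenol
Product: 13 4-bromo-2-(3-hydroxy-3-methylbutyl)phenol
Conditions: NBS (1.0 equiv), MeCN, −10 → 0 °C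
Reagents that add atoms: N-bromosuccinimide, O=C1CCC(=O)N1Br
Why: Electrophilic aromatic bromination; in acetonitrile NBS brominates phenols para to the hydroxyl, and that position is free and less hindered than the remaining ortho carbon.

**Step 8**
Reactants: 13 4-bromo-2-(3-hydroxy-3-methylbutyl)phenol
Product: 14 4-bromo-1-(methoxymethoxy)-2-[3-(methoxymethoxy)-3-methylbutyl]benzene
Conditions: MOMCl (4 equiv), i-Pr2NEt (5 equiv), Bu4NI (cat.), CH2Cl2, 0 → 40 °C
Reagents that add atoms: chloromethyl methyl ether (MOMCl), COCCl
Why: Acetal protection of both hydroxyls in one operation; the phenol reacts readily, and the tertiary alcohol needs the iodide catalyst and gentle warming.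

**Step 9**
Reactants: 14 4-bromo-1-(methoxymethoxy)-2-[3-(methoxymethoxy)-3-methylbutyl]benzene; 15 2-chloro-N-methoxy-N-methylacetamide
Product: 17 2-chloro-1-{4-(methoxymethoxy)-3-[3-(methoxymethoxy)-3-methylbutyl]phenyl}ethan-1-one, via aryllithium 16 (not isolated)
Conditions: n-BuLi, THF, −78 °C; 15, −78 → −20 °C; aq. NH4Cl
Reagents that add atoms: none
Why: Bromine–lithium exchange followed by Weinreb ketone synthesis; the chelated tetrahedral adduct persists until the quench, which prevents a second addition and delivers the α-chloroketone directly.

**Step 10**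
Reactants: 9 6-hydroxy-2,4-bis(methoxymethoxy)-3-(3-methylbut-2-en-1-yl)benzaldehyde; 17 2-chloro-1-{4-(methoxymethoxy)-3-[3-(methoxymethoxy)-3-methylbutyl]phenyl}ethan-1-one
Product: 18 6-(2-{4-(methoxymethoxy)-3-[3-(methoxymethoxy)-3-methylbutyl]phenyl}-2-oxoethoxy)-2,4-bis(methoxymethoxy)-3-(3-methylbut-2-en-1-yl)benzaldehyde
Conditions: K2CO3 (1.5 equiv), KI (10 mol%), acetone, rt → 40 °C
Reagents that add atoms: none
Why: Williamson ether synthesis with Finkelstein activation of the chloride; the phenol ortho to the aldehyde is acidic enough for carbonate, and the low temperature should keep the product from undergoing base-induced aldol closure.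

**Step 11**
Reactants: 18 6-(2-{4-(methoxymethoxy)-3-[3-(methoxymethoxy)-3-methylbutyl]phenyl}-2-oxoethoxy)-2,4-bis(methoxymethoxy)-3-(3-methylbut-2-en-1-yl)benzaldehyde
Product: 20 (3RS)-3-hydroxy-5,7-bis(methoxymethoxy)-3-{4-(methoxymethoxy)-3-[3-(methoxymethoxy)-3-methylbutyl]phenyl}-6-(3-methylbut-2-en-1-yl)-2,3-dihydro-4H-chromen-4-one (racemic), via Breslow intermediate 19 (not isolated)
Conditions: 2-(pentafluorophenyl)-6,7-dihydro-5H-pyrrolo[2,1-c][1,2,4]triazol-2-ium tetrafluoroborate (15 mol%), Et3N (15 mol%), PhMe, 25 → 40 °C, Ar
Reagents that add atoms: none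
Why: Deprotonation of the triazolium salt gives the carbene, which adds to the aldehyde carbon (C4) of 18; proton transfer gives Breslow intermediate 19, an enaminol that is nucleophilic at C4. This acyl-anion equivalent adds to the tethered aryl ketone carbon (C3), and collapse of the adduct releases the carbene and leaves the α-hydroxy ketone 20. The closest known reaction type is the carbene-catalysed intramolecular crossed aldehyde–ketone benzoin cyclisation of 2-(2-oxoalkoxy)benzaldehydes to 3-hydroxychroman-4-ones. Ring C closes in a 6-exo-trig mode, since C4 attacks the ketone carbon and the ketone oxygen stays outside the new ring. The new stereocentre C3 has no controlling element because catalyst and substrate are achiral, so 20 should form as a racemate, which is harmless because C3 becomes sp2 in step 12. Crossed selectivity rests on two substrate features: only the aldehyde can form a Breslow intermediate, and the hindered 2,6-dioxygenated aldehyde is a poor acceptor for intermolecular homo-benzoin while the ketone is held within reach by the O1–C2 tether. The competing base-mediated aldol closure of the O–CH2–C(=O) methylene onto the aldehyde is held back by a catalytic amount of a weak amine base in a non-polar solvent, which the acidic N-pentafluorophenyl triazolium salt permits. Acetals, the prenyl alkene and the aryl ether are inert under these conditions.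

**Step 12**
Reactants: 20 (3RS)-3-hydroxy-5,7-bis(methoxymethoxy)-3-{4-(methoxymethoxy)-3-[3-(methoxymethoxy)-3-methylbutyl]phenyl}-6-(3-methylbut-2-en-1-yl)-2,3-dihydro-4H-chromen-4-one
Product: 22 5,7-bis(methoxymethoxy)-3-{4-(methoxymethoxy)-3-[3-(methoxymethoxy)-3-methylbutyl]phenyl}-6-(3-methylbut-2-en-1-yl)-4H-chromen-4-one, via sulfamate ester 21 (not isolated)
Conditions: Burgess reagent (2.5 equiv), THF, rt → 60 °C
Reagents that add atoms: none
Why: Burgess dehydration: the carbinol oxygen attacks sulfur with loss of Et3N to give sulfamate 21, which undergoes intramolecular syn elimination (Ei) with a C2 hydrogen. Only C2 carries β-hydrogens, so the alkene can form only at C2=C3, and the gain of the conjugated pyranone drives the step. The acetal on the side-chain tertiary oxygen keeps that carbinol out of the reaction.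

**Step 13**
Reactants: 22 5,7-bis(methoxymethoxy)-3-{4-(methoxymethoxy)-3-[3-(methoxymethoxy)-3-methylbutyl]phenyl}-6-(3-methylbut-2-en-1-yl)-4H-chromen-4-one
Product: 23 coloratanin A, 5,7-dihydroxy-3-[4-hydroxy-3-(3-hydroxy-3-methylbutyl)phenyl]-6-(3-methylbut-2-en-1-yl)-4H-chromen-4-one
Conditions: 2 M aq. HCl, MeOH/THF, 40 °C
Reagents that add atoms: none
Why: Acid-catalysed transacetalisation of the four methoxymethyl ethers to methanol; the O5 acetal next to the C4 carbonyl should go first and the others follow. Dilute acid at 40 °C lies below the conditions under which a prenyl group closes onto a neighbouring phenol or a tertiary carbinol ionises.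

## Compound list

1 | phloroglucinol (benzene-1,3,5-triol) | Oc1cc(O)cc(O)c1 | starting material
2 | 3,5-bis(methoxymethoxy)phenol | COCOc1cc(O)cc(OCOC)c1 | intermediate
3 | [3,5-bis(methoxymethoxy)phenoxy]tri(propan-2-yl)silane | COCOc1cc(O[Si](C(C)C)(C(C)C)C(C)C)cc(OCOC)c1 | intermediate
4 | prenyl bromide (1-bromo-3-methylbut-2-ene) | CC(C)=CCBr | starting material
5 | {2,6-bis(methoxymethoxy)-4-[tri(propan-2-yl)silyloxy]phenyl}lithium | [Li]c1c(OCOC)cc(O[Si](C(C)C)(C(C)C)C(C)C)cc1OCOC | intermediate (not isolated)
6 | {2,6-bis(methoxymethoxy)-4-[tri(propan-2-yl)silyloxy]phenyl}copper | [Cu]c1c(OCOC)cc(O[Si](C(C)C)(C(C)C)C(C)C)cc1OCOC | intermediate (not isolated)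
7 | [3,5-bis(methoxymethoxy)-4-(3-methylbut-2-en-1-yl)phenoxy]tri(propan-2-yl)silane | COCOc1cc(O[Si](C(C)C)(C(C)C)C(C)C)cc(OCOC)c1CC=C(C)C | intermediate
8 | 3,5-bis(methoxymethoxy)-4-(3-methylbut-2-en-1-yl)phenol | COCOc1cc(O)cc(OCOC)c1CC=C(C)C | intermediate
9 | 6-hydroxy-2,4-bis(methoxymethoxy)-3-(3-methylbut-2-en-1-yl)benzaldehyde | O=Cc1c(O)cc(OCOC)c(CC=C(C)C)c1OCOC | intermediate
10 | 3,4-dihydrocoumarin (chroman-2-one) | O=C1CCc2ccccc2O1 | starting material
11 | bromomagnesium 2-(3-oxobutyl)phenoxide | CC(=O)CCc1ccccc1O[Mg]Br | intermediate (not isolated)
12 | 2-(3-hydroxy-3-methylbutyl)phenol | CC(C)(O)CCc1ccccc1O | intermediate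
13 | 4-bromo-2-(3-hydroxy-3-methylbutyl)phenol | CC(C)(O)CCc1cc(Br)ccc1O | intermediate
14 | 4-bromo-1-(methoxymethoxy)-2-[3-(methoxymethoxy)-3-methylbutyl]benzene | COCOc1ccc(Br)cc1CCC(C)(C)OCOC | intermediate
15 | 2-chloro-N-methoxy-N-methylacetamide | CON(C)C(=O)CCl | starting material
16 | {4-(methoxymethoxy)-3-[3-(methoxymethoxy)-3-methylbutyl]phenyl}lithium | [Li]c1ccc(OCOC)c(CCC(C)(C)OCOC)c1 | intermediate (not isolated)
17 | 2-chloro-1-{4-(methoxymethoxy)-3-[3-(methoxymethoxy)-3-methylbutyl]phenyl}ethan-1-one | COCOc1ccc(C(=O)CCl)cc1CCC(C)(C)OCOC | intermediate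
18 | 6-(2-{4-(methoxymethoxy)-3-[3-(methoxymethoxy)-3-methylbutyl]phenyl}-2-oxoethoxy)-2,4-bis(methoxymethoxy)-3-(3-methylbut-2-en-1-yl)benzaldehyde | O=Cc1c(OCC(=O)c2ccc(OCOC)c(CCC(C)(C)OCOC)c2)cc(OCOC)c(CC=C(C)C)c1OCOC | intermediate
19 | Breslow intermediate: enaminol formed from the aldehyde carbon of 18 and 2-(pentafluorophenyl)-6,7-dihydro-5H-pyrrolo[2,1-c][1,2,4]triazol-3-ylidene | OC(=C1N(c2c(F)c(F)c(F)c(F)c2F)N=C2CCCN12)c1c(OCC(=O)c2ccc(OCOC)c(CCC(C)(C)OCOC)c2)cc(OCOC)c(CC=C(C)C)c1OCOC | intermediate (not isolated)
20 | (3RS)-3-hydroxy-5,7-bis(methoxymethoxy)-3-{4-(methoxymethoxy)-3-[3-(methoxymethoxy)-3-methylbutyl]phenyl}-6-(3-methylbut-2-en-1-yl)-2,3-dihydro-4H-chromen-4-one (racemic, one enantiomer drawn) | O=C1c2c(OCOC)c(CC=C(C)C)c(OCOC)cc2OC[C@]1(O)c1ccc(OCOC)c(CCC(C)(C)OCOC)c1 | intermediate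
21 | N-(methoxycarbonyl)sulfamate ester at O3 of 20, present as its triethylammonium salt (racemic, one enantiomer drawn) | O=C1c2c(OCOC)c(CC=C(C)C)c(OCOC)cc2OC[C@]1(OS(=O)(=O)NC(=O)OC)c1ccc(OCOC)c(CCC(C)(C)OCOC)c1 | intermediate (not isolated)
22 | 5,7-bis(methoxymethoxy)-3-{4-(methoxymethoxy)-3-[3-(methoxymethoxy)-3-methylbutyl]phenyl}-6-(3-methylbut-2-en-1-yl)-4H-chromen-4-one | COCOc1cc2occ(-c3ccc(OCOC)c(CCC(C)(C)OCOC)c3)c(=O)c2c(OCOC)c1CC=C(C)C | intermediate
23 | coloratanin A (no stereocentre) | CC(C)=CCc1c(O)cc2occ(-c3ccc(O)c(CCC(C)(C)O)c3)c(=O)c2c1O | target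

## Step count and least certain steps

Total: 13 steps. Longest linear sequence: 9 steps (steps 1–5 and 10–13, from 1). The ring B branch (steps 6–9, from 10) has 4 steps and joins at step 10.

**Step 11 (key step).** The aldehyde carbon is flanked by two oxygen substituents and is electron-rich, so carbene addition and Breslow formation may be slow. That would leave time for base-mediated aldol closure and dehydration to an aroylbenzofuran, or for air oxidation of the Breslow intermediate. The fallback abandons the C3–C4 closure and builds the isoflavone by cross-coupling; it sets out from 9 and 14 and comes back at 22, so it also bypasses step 12.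
- Addition of MeMgBr (2.5 equiv, THF, −78 → 0 °C) to 9 should give the benzylic alcohol 2-(1-hydroxyethyl)-3,5-bis(methoxymethoxy)-4-(3-methylbut-2-en-1-yl)phenol F1.
- Oxidation with MnO2 in CH2Cl2 should give the ketone 1-[6-hydroxy-2,4-bis(methoxymethoxy)-3-(3-methylbut-2-en-1-yl)phenyl]ethan-1-one F2.
- Condensation with N,N-dimethylformamide dimethyl acetal at 90 °C should give the enaminone (E)-3-(dimethylamino)-1-[6-hydroxy-2,4-bis(methoxymethoxy)-3-(3-methylbut-2-en-1-yl)phenyl]prop-2-en-1-one F3.
- Iodine in pyridine/CHCl3 should cyclise it to 3-iodo-5,7-bis(methoxymethoxy)-6-(3-methylbut-2-en-1-yl)-4H-chromen-4-one F4.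
- Separately, bromine–lithium exchange on 14 and trapping with 2-isopropoxy-4,4,5,5-tetramethyl-1,3,2-dioxaborolane should give the boronate 2-{4-(methoxymethoxy)-3-[3-(methoxymethoxy)-3-methylbutyl]phenyl}-4,4,5,5-tetramethyl-1,3,2-dioxaborolane F5.
- Suzuki–Miyaura coupling of F4 with F5 (Pd(dppf)Cl2, K2CO3, 1,4-dioxane/H2O, 80 °C) should give 22.

**Step 12.** The hindered tertiary carbinol next to the carbonyl may be sulfonylated slowly. The elimination has cationic character at a carbon that the carbonyl destabilises, so heating with amine present could instead open the ring by retro-benzoin. The fallback replaces dehydration by reductive removal of the C3 oxygen followed by dehydrogenation; it sets out from 20 and comes back at 22.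
- SmI2 in THF/MeOH at −78 °C should cleave the C3–O bond of the α-hydroxy ketone to give the isoflavanone 5,7-bis(methoxymethoxy)-3-{4-(methoxymethoxy)-3-[3-(methoxymethoxy)-3-methylbutyl]phenyl}-6-(3-methylbut-2-en-1-yl)-2,3-dihydro-4H-chromen-4-one F6 (racemic).
- TMSOTf/Et3N should convert it into the silyl enol ether {5,7-bis(methoxymethoxy)-3-{4-(methoxymethoxy)-3-[3-(methoxymethoxy)-3-methylbutyl]phenyl}-6-(3-methylbut-2-en-1-yl)-2H-chromen-4-yl}oxy(trimethyl)silane F7.
- Saegusa–Ito oxidation with Pd(OAc)2 in MeCN should install the C2=C3 double bond and give 22.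

**Step 13.** Protonation of the prenyl alkene followed by closure onto O5 or O7 may compete. So may ionisation of the tertiary carbinol with closure onto O4′ or elimination, or incomplete cleavage of the tertiary acetal. The fallback sets out from 22 and gives 23 directly. It replaces protic solvolysis by thiol-assisted Lewis-acid cleavage in an aprotic medium (ZnBr2, n-PrSH, CH2Cl2, 0 °C, a few minutes). The acetal carbon is transferred to sulfur and no free proton source is present to ionise the carbinol or protonate the alkene.

**Step 9.** Proton transfer from the acidic CH2Cl group of 15 to the aryllithium would return the debrominated arene; displacement of chloride may compete with acylation. The fallback introduces the halogen after the ketone; it sets out from 14 and comes back at 18.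
- The aryllithium from 14 is acylated with N-methoxy-N-methylacetamide to give 1-{4-(methoxymethoxy)-3-[3-(methoxymethoxy)-3-methylbutyl]phenyl}ethan-1-one F8.
- LiHMDS/TMSCl at −78 °C should give the silyl enol ether trimethyl[(1-{4-(methoxymethoxy)-3-[3-(methoxymethoxy)-3-methylbutyl]phenyl}ethenyl)oxy]silane F9.
- NBS in THF at 0 °C should give, under neutral conditions, the phenacyl bromide 2-bromo-1-{4-(methoxymethoxy)-3-[3-(methoxymethoxy)-3-methylbutyl]phenyl}ethan-1-one F10.
- F10 is used in place of 17 under the conditions of step 10 to give 18.

**Step 10.** Once the ether has formed, carbonate may trigger aldol closure of the O–CH2–C(=O) methylene onto the aldehyde (benzofuran formation); the hydrogen-bonded phenol may also alkylate slowly. The fallback forms the same O1–C2 bond without base; it sets out from 17 and 9 and comes back at 18.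
- Sodium formate in aqueous ethanol at reflux should convert 17 into the α-hydroxy ketone 2-hydroxy-1-{4-(methoxymethoxy)-3-[3-(methoxymethoxy)-3-methylbutyl]phenyl}ethan-1-one F11.
- Mitsunobu etherification of 9 with F11 (PPh3, DIAD, THF, 0 °C) should give 18.

## Further compounds

F1 | step 11 | 2-(1-hydroxyethyl)-3,5-bis(methoxymethoxy)-4-(3-methylbut-2-en-1-yl)phenol (racemic) | CC(O)c1c(O)cc(OCOC)c(CC=C(C)C)c1OCOC
F2 | step 11 | 1-[6-hydroxy-2,4-bis(methoxymethoxy)-3-(3-methylbut-2-en-1-yl)phenyl]ethan-1-one | CC(=O)c1c(O)cc(OCOC)c(CC=C(C)C)c1OCOC
F3 | step 11 | (E)-3-(dimethylamino)-1-[6-hydroxy-2,4-bis(methoxymethoxy)-3-(3-methylbut-2-en-1-yl)phenyl]prop-2-en-1-one | CN(C)/C=C/C(=O)c1c(O)cc(OCOC)c(CC=C(C)C)c1OCOC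
F4 | step 11 | 3-iodo-5,7-bis(methoxymethoxy)-6-(3-methylbut-2-en-1-yl)-4H-chromen-4-one | COCOc1cc2occ(I)c(=O)c2c(OCOC)c1CC=C(C)C
F5 | step 11 | 2-{4-(methoxymethoxy)-3-[3-(methoxymethoxy)-3-methylbutyl]phenyl}-4,4,5,5-tetramethyl-1,3,2-dioxaborolane | COCOc1ccc(B2OC(C)(C)C(C)(C)O2)cc1CCC(C)(C)OCOC
F6 | step 12 | 5,7-bis(methoxymethoxy)-3-{4-(methoxymethoxy)-3-[3-(methoxymethoxy)-3-methylbutyl]phenyl}-6-(3-methylbut-2-en-1-yl)-2,3-dihydro-4H-chromen-4-one (racemic) | COCOc1cc2OCC(c3ccc(OCOC)c(CCC(C)(C)OCOC)c3)C(=O)c2c(OCOC)c1CC=C(C)C
F7 | step 12 | {5,7-bis(methoxymethoxy)-3-{4-(methoxymethoxy)-3-[3-(methoxymethoxy)-3-methylbutyl]phenyl}-6-(3-methylbut-2-en-1-yl)-2H-chromen-4-yl}oxy(trimethyl)silane | COCOc1cc2OCC(c3ccc(OCOC)c(CCC(C)(C)OCOC)c3)=C(O[Si](C)(C)C)c2c(OCOC)c1CC=C(C)C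
F0 | step 13 | none | none
F8 | step 9 | 1-{4-(methoxymethoxy)-3-[3-(methoxymethoxy)-3-methylbutyl]phenyl}ethan-1-one | COCOc1ccc(C(C)=O)cc1CCC(C)(C)OCOC
F9 | step 9 | trimethyl[(1-{4-(methoxymethoxy)-3-[3-(methoxymethoxy)-3-methylbutyl]phenyl}ethenyl)oxy]silane | C=C(O[Si](C)(C)C)c1ccc(OCOC)c(CCC(C)(C)OCOC)c1
F10 | step 9 | 2-bromo-1-{4-(methoxymethoxy)-3-[3-(methoxymethoxy)-3-methylbutyl]phenyl}ethan-1-one | COCOc1ccc(C(=O)CBr)cc1CCC(C)(C)OCOC
F11 | step 10 | 2-hydroxy-1-{4-(methoxymethoxy)-3-[3-(methoxymethoxy)-3-methylbutyl]phenyl}ethan-1-one | COCOc1ccc(C(=O)CO)cc1CCC(C)(C)OCOC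
A1 | alternative 1 | 3-{4-[tert-butyl(dimethyl)silyloxy]-3-(3-hydroxy-3-methylbutyl)phenyl}-5,7-bis(methoxymethoxy)-6-(3-methylbut-2-en-1-yl)-4H-chromen-4-one | COCOc1cc2occ(-c3ccc(O[Si](C)(C)C(C)(C)C)c(CCC(C)(C)O)c3)c(=O)c2c(OCOC)c1CC=C(C)C
A2 | alternative 1 | (E)-3-(dimethylamino)-1-[6-hydroxy-2,4-bis(methoxymethoxy)-3-(3-methylbut-2-en-1-yl)phenyl]prop-2-en-1-one | CN(C)/C=C/C(=O)c1c(O)cc(OCOC)c(CC=C(C)C)c1OCOC
A3 | alternative 1 | 4-[tert-butyl(dimethyl)silyloxy]-3-(3-hydroxy-3-methylbutyl)benzenediazonium tetrafluoroborate | CC(C)(C)[Si](C)(C)Oc1ccc(cc1CCC(C)(C)O)[N+]#N.F[B-](F)(F)F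
A4 | alternative 2 | 5-hydroxy-3-{4-(methoxymethoxy)-3-[3-(methoxymethoxy)-3-methylbutyl]phenyl}-6-(3-methylbut-2-en-1-yl)-7-[tri(propan-2-yl)silyloxy]-4H-chromen-4-one | CC(C)=CCc1c(O[Si](C(C)C)(C(C)C)C(C)C)cc2occ(-c3ccc(OCOC)c(CCC(C)(C)OCOC)c3)c(=O)c2c1O
A5 | alternative 2 | 2-diazo-1-(5-{4-(methoxymethoxy)-3-[3-(methoxymethoxy)-3-methylbutyl]phenyl}-4-oxo-4H-pyran-2-yl)ethan-1-one | COCOc1ccc(cc1CCC(C)(C)OCOC)-c1coc(cc1=O)C(=O)C=[N+]=[N-]
A6 | alternative 2 | [(5-methylhex-4-en-1-yn-1-yl)oxy]tri(propan-2-yl)silane | CC(C)=CCC#CO[Si](C(C)C)(C(C)C)C(C)C
A7 | alternative 3 | 5,7-bis(methoxymethoxy)-3-{4-(methoxymethoxy)-3-[3-(methoxymethoxy)-3-methylbutyl]phenyl}-6-(3-methylbut-2-en-1-yl)-4H-chromen-4-one (same structure as 22) | COCOc1cc2occ(-c3ccc(OCOC)c(CCC(C)(C)OCOC)c3)c(=O)c2c(OCOC)c1CC=C(C)C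
A8 | alternative 3 | 3,5-bis(methoxymethoxy)-4-(3-methylbut-2-en-1-yl)-2-(trimethylsilyl)phenyl trifluoromethanesulfonate | COCOc1cc(OS(=O)(=O)C(F)(F)F)c([Si](C)(C)C)c(OCOC)c1CC=C(C)C
A9 | alternative 3 | methyl 2-{4-(methoxymethoxy)-3-[3-(methoxymethoxy)-3-methylbutyl]phenyl}-3-oxopropanoate (racemic, enolisable) | COC(=O)C(C=O)c1ccc(OCOC)c(CCC(C)(C)OCOC)c1
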